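The six-membered ring is cut at C2–C3 and C4–C5 (target numbered as 7-oxabicyclo[4.1.0]heptan-2-one). What remains is a 3-methylfuran-2-ol unit (C5, C6, C1, C2), whose ring oxygen becomes the 5-hydroxyl and whose 2-oxygen becomes the C2 ketone, and an enone C=C (C3, C4). The cis 3-O/5-O pair and the 1,4-related C2/C5 oxygens are exploited: a di-tert-butylsilylene ties the furan 2-oxygen to the future 3-oxygen, an intramolecular furan Diels–Alder reaction forms both bonds, and the strained oxanorbornene collapses to a silylene-bridged 4-oxycyclohexenone with C3, C4 and C5 relayed from one proline-made carbinol centre. Methylenation, silylene opening with acetylation, epoxidation and desilylation finish.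

Key step: step 6

Remark: the β-silyloxy enone of 10 is taken to react as its thermodynamically preferred E isomer, E/Z exchange of such vinylogous silyl esters being easy; "angeloyl" means (2Z)-2-methylbut-2-enoyl.

Step 1
Reactants: 1 6-methylhept-5-en-2-one
Product: 3 (3S)-3-hydroxy-6-methylhept-5-en-2-one, via aminoxy ketone 2 (not isolated)
Conditions: PhNO (slow addition), D-proline (20 mol%), DMSO, rt; then Zn, AcOH, 0 °C
Reagents that add atoms: nitrosobenzene O=Nc1ccccc1
Why: Proline-catalysed α-aminoxylation (O-selective nitroso aldol) proceeds through the more substituted E-enamine, whose carboxylic acid directs nitrosobenzene to one face so that D-proline should give the S centre, and Zn/AcOH then cleaves the N–O bond reductively.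

Step 2
Reactants: 3 (3S)-3-hydroxy-6-methylhept-5-en-2-one; 4 angelic acid
Product: 5 (3S)-6-methyl-2-oxohept-5-en-3-yl (2Z)-2-methylbut-2-enoate
Conditions: 4, 2,4,6-trichlorobenzoyl chloride, Et3N, toluene, rt; then 3, 60 °C
Reagents that add atoms: none
Why: Yamaguchi esterification through the mixed anhydride, run without DMAP, acylates the α-ketol and should keep the Z geometry of the angelate.

Step 3
Reactants: 5 (3S)-6-methyl-2-oxohept-5-en-3-yl (2Z)-2-methylbut-2-enoate
Product: 6 (1E,4S)-1-(dimethylamino)-7-methyl-3-oxoocta-1,6-dien-4-yl (2Z)-2-methylbut-2-enoate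
Conditions: Me2NCH(OMe)2 (neat), 80 °C
Reagents that add atoms: N,N-dimethylformamide dimethyl acetal COC(OC)N(C)C
Why: Condensation of a methyl ketone with a formamide acetal (enaminone synthesis) can take place only at the methyl group because C-3 carries a single hydrogen, and it gives the E-vinylogous amide.

Step 4
Reactants: 6 (1E,4S)-1-(dimethylamino)-7-methyl-3-oxoocta-1,6-dien-4-yl (2Z)-2-methylbut-2-enoate
Product: 7 (1Z,4S)-1-hydroxy-7-methyl-3-oxoocta-1,6-dien-4-yl (2Z)-2-methylbut-2-enoate (enol form of the 3-oxo aldehyde)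
Conditions: 1 M HCl, THF, 0 °C
Reagents that add atoms: water O
Why: Acid hydrolysis of the vinylogous amide releases the 3-oxo aldehyde as its chelated Z-enol while the hindered conjugated ester should survive.

Step 5
Reactants: 7 (1Z,4S)-1-hydroxy-7-methyl-3-oxoocta-1,6-dien-4-yl (2Z)-2-methylbut-2-enoate; 8 3-methylfuran-2(5H)-one
Product: 10 (1E,4S)-1-({di-tert-butyl[(3-methylfuran-2-yl)oxy]silyl}oxy)-7-methyl-3-oxoocta-1,6-dien-4-yl (2Z)-2-methylbut-2-enoate, via furyloxysilyl triflate 9 (not isolated)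
Conditions: 8, tBu2Si(OTf)2, Et3N, CH2Cl2, −78 → 0 °C; then 7, Et3N, 0 °C → rt
Reagents that add atoms: di-tert-butylsilyl bis(trifluoromethanesulfonate) CC(C)(C)[Si](OS(=O)(=O)C(F)(F)F)(OS(=O)(=O)C(F)(F)F)C(C)(C)C
Why: Two consecutive enol O-silylations (soft enolisation with a silyl triflate and Et3N): the first triflate turns the butenolide into its 2-silyloxyfuran, the hindered second one is slow enough to be reserved for the formyl oxygen of 7, and the resulting vinylogous silyl ester should relax to the E isomer.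

Step 6
Reactants: 10 (1E,4S)-1-({di-tert-butyl[(3-methylfuran-2-yl)oxy]silyl}oxy)-7-methyl-3-oxoocta-1,6-dien-4-yl (2Z)-2-methylbut-2-enoate
Product: 12 (2S)-1-[(1R,5R,9S)-3,3-di-tert-butyl-7-methyl-6-oxo-2,4-dioxa-3-silabicyclo[3.3.1]non-7-en-9-yl]-5-methyl-1-oxohex-4-en-2-yl (2Z)-2-methylbut-2-enoate, via silyl ketal oxanorbornene 11 (not isolated)
Conditions: toluene (0.005 M), BHT, 80 °C
Reagents that add atoms: none
Why: Proposed new method: heat brings the 2-silyloxyfuran (4π) and the tethered E-β-silyloxy enone (2π) to a concerted intramolecular Diels–Alder reaction that forms C9–C1 and C5–C6 (numbering of 12), and the strained 1-silyloxy-7-oxanorbornene 11 then opens by heterolysis of its bridgehead C–O bond with O-to-O silyl transfer to the released alkoxide; the closest known reactions are the intramolecular furan Diels–Alder/oxabridge-opening cascade of 2-amidofurans tethered through the heteroatom and silicon-tethered Diels–Alder reactions. The carbocycle closes suprafacially in the [4+2] mode, the five-membered dioxasilolane of 11 closes with the three-atom tether exo (syn to the oxygen bridge), and the six-membered dioxasilinane of 12 closes by the silyl shift. C-1 (oxygen from the furan ring) and C-5 (tether oxygen) are therefore cis, C-9 is trans to both because the E-alkene puts the acyl group endo, and the absolute sense is relayed from the S carbinol centre: the s-cis enone should be attacked on the face bearing the α-hydrogen while the C–O(angelate) bond lies anti to the carbonyl dipole. The step needs a regiochemistry opposite to the natural polarity of a silyloxyfuran (C-5 of the furan to the enone β-carbon), which only the O–Si–O tether can enforce, and a facial selectivity that rests on 1,2-induction from the acyclic stereocentre and is the weaker control element.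

Step 7
Reactants: 12 (2S)-1-[(1R,5R,9S)-3,3-di-tert-butyl-7-methyl-6-oxo-2,4-dioxa-3-silabicyclo[3.3.1]non-7-en-9-yl]-5-methyl-1-oxohex-4-en-2-yl (2Z)-2-methylbut-2-enoate
Product: 13 (3S)-2-[(1R,5R,9S)-3,3-di-tert-butyl-7-methyl-6-oxo-2,4-dioxa-3-silabicyclo[3.3.1]non-7-en-9-yl]-6-methylhepta-1,5-dien-3-yl (2Z)-2-methylbut-2-enoate
Conditions: Cp2Ti(μ-Cl)(μ-CH2)AlMe2, pyridine, THF, −40 → 0 °C
Reagents that add atoms: Tebbe reagent C[Al](C)Cl.C=[Ti](C1C=CC=C1)C1C=CC=C1
Why: Tebbe olefination is non-basic, so the epimerisable C-9 with its two β-oxygens is safe, and the reagent should prefer the inductively activated α-acyloxy ketone to the conjugated ring carbonyl that is flanked by the C-7 methyl and the silylene.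

Step 8
Reactants: 13 (3S)-2-[(1R,5R,9S)-3,3-di-tert-butyl-7-methyl-6-oxo-2,4-dioxa-3-silabicyclo[3.3.1]non-7-en-9-yl]-6-methylhepta-1,5-dien-3-yl (2Z)-2-methylbut-2-enoate
Product: 15 (3S)-2-[(1R,2R,6R)-2-(acetyloxy)-6-{[di-tert-butyl(fluoro)silyl]oxy}-4-methyl-3-oxocyclohex-4-en-1-yl]-6-methylhepta-1,5-dien-3-yl (2Z)-2-methylbut-2-enoate, via hydroxy fluorosilyl ether 14 (not isolated)
Conditions: Bu4NF (1.0 equiv), AcOH, THF, −20 °C; then Ac2O, DMAP, pyridine, 0 °C
Reagents that add atoms: tetrabutylammonium fluoride CCCC[N+](CCCC)(CCCC)CCCC.[F-]; acetic anhydride CC(=O)OC(C)=O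
Why: Fluoride attack at silicon opens the di-tert-butylsilylene (mono-desilylation to a fluorosilyl ether) with loss of the better leaving group, the α-ketol oxygen, so silicon should stay on the allylic oxygen and the freed hydroxyl is then acetylated by DMAP-catalysed acylation.

Step 9
Reactants: 15 (3S)-2-[(1R,2R,6R)-2-(acetyloxy)-6-{[di-tert-butyl(fluoro)silyl]oxy}-4-methyl-3-oxocyclohex-4-en-1-yl]-6-methylhepta-1,5-dien-3-yl (2Z)-2-methylbut-2-enoate
Product: 16 (3S)-2-[(1R,3R,4R,5S,6R)-3-(acetyloxy)-5-{[di-tert-butyl(fluoro)silyl]oxy}-1-methyl-2-oxo-7-oxabicyclo[4.1.0]heptan-4-yl]-6-methylhepta-1,5-dien-3-yl (2Z)-2-methylbut-2-enoate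
Conditions: tBuOOH (decane), DBU, CH2Cl2, 0 °C
Reagents that add atoms: tert-butyl hydroperoxide CC(C)(C)OO
Why: Weitz–Scheffer nucleophilic epoxidation: the hydroperoxide anion adds to the enone β-carbon anti to the bulky 6-silyloxy group in the now all-equatorial half-chair, so the epoxide should form trans to that oxygen and cis to the side chain.

Step 10
Reactants: 16 (3S)-2-[(1R,3R,4R,5S,6R)-3-(acetyloxy)-5-{[di-tert-butyl(fluoro)silyl]oxy}-1-methyl-2-oxo-7-oxabicyclo[4.1.0]heptan-4-yl]-6-methylhepta-1,5-dien-3-yl (2Z)-2-methylbut-2-enoate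
Product: 17 (3S)-2-[(1R,3R,4S,5S,6R)-3-(acetyloxy)-5-hydroxy-1-methyl-2-oxo-7-oxabicyclo[4.1.0]heptan-4-yl]-6-methylhepta-1,5-dien-3-yl (2Z)-2-methylbut-2-enoate
Conditions: HF·pyridine, pyridine, THF, 0 °C
Reagents that add atoms: none
Why: Buffered HF·pyridine cleaves the fluorosilyl ether (fluoride desilylation) and should leave the epoxy ketone and the two esters untouched.

Compound list
1 | 6-methylhept-5-en-2-one | CC(=O)CCC=C(C)C | starting material
2 | (3S)-6-methyl-3-[(phenylamino)oxy]hept-5-en-2-one | CC(=O)[C@H](CC=C(C)C)ONc1ccccc1 | intermediate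
3 | (3S)-3-hydroxy-6-methylhept-5-en-2-one | CC(=O)[C@H](CC=C(C)C)O | intermediate
4 | angelic acid [(2Z)-2-methylbut-2-enoic acid] | C/C=C(/C)C(=O)O | starting material
5 | (3S)-6-methyl-2-oxohept-5-en-3-yl (2Z)-2-methylbut-2-enoate | CC(=O)[C@H](CC=C(C)C)OC(=O)/C(C)=C\C | intermediate
6 | (1E,4S)-1-(dimethylamino)-7-methyl-3-oxoocta-1,6-dien-4-yl (2Z)-2-methylbut-2-enoate | CN(C)/C=C/C(=O)[C@H](CC=C(C)C)OC(=O)/C(C)=C\C | intermediate
7 | (1Z,4S)-1-hydroxy-7-methyl-3-oxoocta-1,6-dien-4-yl (2Z)-2-methylbut-2-enoate (enol form of the 3-oxo aldehyde) | O/C=C\C(=O)[C@H](CC=C(C)C)OC(=O)/C(C)=C\C | intermediate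
8 | 3-methylfuran-2(5H)-one | CC1=CCOC1=O | starting material
9 | di-tert-butyl[(3-methylfuran-2-yl)oxy]silyl trifluoromethanesulfonate | Cc1ccoc1O[Si](C(C)(C)C)(C(C)(C)C)OS(=O)(=O)C(F)(F)F | intermediate
10 | (1E,4S)-1-({di-tert-butyl[(3-methylfuran-2-yl)oxy]silyl}oxy)-7-methyl-3-oxoocta-1,6-dien-4-yl (2Z)-2-methylbut-2-enoate | Cc1ccoc1O[Si](C(C)(C)C)(C(C)(C)C)O/C=C/C(=O)[C@H](CC=C(C)C)OC(=O)/C(C)=C\C | intermediate
11 | silyl ketal cycloadduct: 3-methyl-7-oxabicyclo[2.2.1]hept-2-ene carrying the (2S)-2-(angeloyloxy)-5-methylhex-4-enoyl group endo at C-6 and a di-tert-butylsilylenedioxy bridge from bridgehead C-4 to exo C-5 | O=C([C@H]1[C@H]2C=C(C)[C@@]3(O2)O[Si](C(C)(C)C)(C(C)(C)C)O[C@H]13)[C@H](CC=C(C)C)OC(=O)/C(C)=C\C | intermediate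
12 | (2S)-1-[(1R,5R,9S)-3,3-di-tert-butyl-7-methyl-6-oxo-2,4-dioxa-3-silabicyclo[3.3.1]non-7-en-9-yl]-5-methyl-1-oxohex-4-en-2-yl (2Z)-2-methylbut-2-enoate | O=C([C@H]1[C@H]2C=C(C)C(=O)[C@@H]1O[Si](C(C)(C)C)(C(C)(C)C)O2)[C@H](CC=C(C)C)OC(=O)/C(C)=C\C | intermediate
13 | (3S)-2-[(1R,5R,9S)-3,3-di-tert-butyl-7-methyl-6-oxo-2,4-dioxa-3-silabicyclo[3.3.1]non-7-en-9-yl]-6-methylhepta-1,5-dien-3-yl (2Z)-2-methylbut-2-enoate | C=C([C@H]1[C@H]2C=C(C)C(=O)[C@@H]1O[Si](C(C)(C)C)(C(C)(C)C)O2)[C@H](CC=C(C)C)OC(=O)/C(C)=C\C | intermediate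
14 | (3S)-2-[(1R,2R,6R)-6-{[di-tert-butyl(fluoro)silyl]oxy}-2-hydroxy-4-methyl-3-oxocyclohex-4-en-1-yl]-6-methylhepta-1,5-dien-3-yl (2Z)-2-methylbut-2-enoate | C=C([C@H]1[C@H](O[Si](F)(C(C)(C)C)C(C)(C)C)C=C(C)C(=O)[C@@H]1O)[C@H](CC=C(C)C)OC(=O)/C(C)=C\C | intermediate
15 | (3S)-2-[(1R,2R,6R)-2-(acetyloxy)-6-{[di-tert-butyl(fluoro)silyl]oxy}-4-methyl-3-oxocyclohex-4-en-1-yl]-6-methylhepta-1,5-dien-3-yl (2Z)-2-methylbut-2-enoate | C=C([C@H]1[C@H](O[Si](F)(C(C)(C)C)C(C)(C)C)C=C(C)C(=O)[C@@H]1OC(C)=O)[C@H](CC=C(C)C)OC(=O)/C(C)=C\C | intermediate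
16 | (3S)-2-[(1R,3R,4R,5S,6R)-3-(acetyloxy)-5-{[di-tert-butyl(fluoro)silyl]oxy}-1-methyl-2-oxo-7-oxabicyclo[4.1.0]heptan-4-yl]-6-methylhepta-1,5-dien-3-yl (2Z)-2-methylbut-2-enoate | C=C([C@H]1[C@H](O[Si](F)(C(C)(C)C)C(C)(C)C)[C@H]2O[C@@]2(C)C(=O)[C@@H]1OC(C)=O)[C@H](CC=C(C)C)OC(=O)/C(C)=C\C | intermediate
17 | (3S)-2-[(1R,3R,4S,5S,6R)-3-(acetyloxy)-5-hydroxy-1-methyl-2-oxo-7-oxabicyclo[4.1.0]heptan-4-yl]-6-methylhepta-1,5-dien-3-yl (2Z)-2-methylbut-2-enoate | C=C([C@H]1[C@H](O)[C@H]2O[C@@]2(C)C(=O)[C@@H]1OC(C)=O)[C@H](CC=C(C)C)OC(=O)/C(C)=C\C | target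

Total step count: 10. Longest linear sequence: 10 steps (1 to 17; 4 and 8 are bought and enter without steps of their own).

Steps most likely to fail

Step 6 (Proposed new method). Intermolecular conjugate addition and oligomerisation may outrun the polarity-mismatched intramolecular cycloaddition, or the facial selectivity may be low. The fallback gives up the tether and uses only known chemistry. It sets out from 7, which Ac2O and pyridine should convert into the E-acetoxy enone F1. Separately, commercial (2E)-4-acetoxy-2-methylbut-2-enal is deacetylated (K2CO3, MeOH) to the hydroxy enal F2, silylated (TBSCl, imidazole) to the silyl ether F3 and dienolised (TESOTf, Et3N) to the bis-silyloxy diene F4. A thermal intermolecular Diels–Alder reaction of F1 and F4 (toluene, 60 °C) should give the cyclohexene F5, with the acyl-bearing carbon para to the diene methyl and the acyl group endo, so that the TBS-oxygen next to the acyl-bearing carbon is cis to it. Tebbe methylenation should give the diene F6, PPTS in MeOH should remove the triethylsilyl group to give the allylic alcohol F7, and Dess–Martin oxidation should give the enone F8. HF·pyridine should then free the hydroxy enone F9, whose carbinol centre is inverted by a Mitsunobu reaction (PPh3, DIAD, chloroacetic acid) to give the chloroacetate F10. Epoxidation with tBuOOH and DBU, anti to the ester, should give the epoxy ketone F11, and thiourea with NaHCO3 removes the chloroacetate, so that the sequence comes back to the route at 17.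

Step 8. Fluoride may open the silylene at the other oxygen or strip silicon completely. The fallback sets out from 13. HF·pyridine should remove the silylene to give the diol F12. TBSCl and imidazole should silylate the more nucleophilic allylic hydroxyl, the α-ketol hydroxyl being hydrogen-bonded and inductively deactivated, to give the silyl ether F13. Ac2O and DMAP should give the acetate F14, tBuOOH and DBU the epoxy ketone F15, and HF·pyridine brings the sequence back to the route at 17.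

Step 7. Methylenation of the ring enone carbonyl may compete with that of the side-chain ketone. The fallback moves the olefination ahead of the fragmentation, so that no second ketone is present. It sets out from 10: the cycloaddition is run at 1.0 GPa in CH2Cl2 at rt, where the cycloadduct 11 should persist, and the crude adduct is treated with the Tebbe reagent at −40 °C to give the methylenated oxanorbornene F16. PPTS in CH2Cl2 then triggers the fragmentation and silyl shift, and the sequence comes back to the route at 13.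

Further compounds
F1 | step 6 | (1E,4S)-1-(acetyloxy)-7-methyl-3-oxoocta-1,6-dien-4-yl (2Z)-2-methylbut-2-enoate | CC(=O)O/C=C/C(=O)[C@H](CC=C(C)C)OC(=O)/C(C)=C\C
F2 | step 6 | (2E)-4-hydroxy-2-methylbut-2-enal | O=C/C(C)=C/CO
F3 | step 6 | (2E)-4-[(tert-butyldimethylsilyl)oxy]-2-methylbut-2-enal | O=C/C(C)=C/CO[Si](C)(C)C(C)(C)C
F4 | step 6 | (1E,3E)-1-[(tert-butyldimethylsilyl)oxy]-3-methyl-4-[(triethylsilyl)oxy]buta-1,3-diene | CC[Si](CC)(CC)O/C=C(C)/C=C/O[Si](C)(C)C(C)(C)C
F5 | step 6 | (2S)-1-{6-(acetyloxy)-2-[(tert-butyldimethylsilyl)oxy]-4-methyl-5-[(triethylsilyl)oxy]cyclohex-3-en-1-yl}-5-methyl-1-oxohex-4-en-2-yl (2Z)-2-methylbut-2-enoate (both silyloxy groups cis to the acyl group, acetoxy trans) | O=C([C@H]1[C@@H](O[Si](C)(C)C(C)(C)C)C=C(C)[C@@H](O[Si](CC)(CC)CC)[C@@H]1OC(C)=O)[C@H](CC=C(C)C)OC(=O)/C(C)=C\C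
F6 | step 6 | (3S)-2-{6-(acetyloxy)-2-[(tert-butyldimethylsilyl)oxy]-4-methyl-5-[(triethylsilyl)oxy]cyclohex-3-en-1-yl}-6-methylhepta-1,5-dien-3-yl (2Z)-2-methylbut-2-enoate (ring configuration as in F5) | C=C([C@H]1[C@@H](O[Si](C)(C)C(C)(C)C)C=C(C)[C@@H](O[Si](CC)(CC)CC)[C@@H]1OC(C)=O)[C@H](CC=C(C)C)OC(=O)/C(C)=C\C
F7 | step 6 | (3S)-2-{6-(acetyloxy)-2-[(tert-butyldimethylsilyl)oxy]-5-hydroxy-4-methylcyclohex-3-en-1-yl}-6-methylhepta-1,5-dien-3-yl (2Z)-2-methylbut-2-enoate (ring configuration as in F5) | C=C([C@H]1[C@@H](O[Si](C)(C)C(C)(C)C)C=C(C)[C@@H](O)[C@@H]1OC(C)=O)[C@H](CC=C(C)C)OC(=O)/C(C)=C\C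
F8 | step 6 | (3S)-2-{2-(acetyloxy)-6-[(tert-butyldimethylsilyl)oxy]-4-methyl-3-oxocyclohex-4-en-1-yl}-6-methylhepta-1,5-dien-3-yl (2Z)-2-methylbut-2-enoate (6-silyloxy cis to the side chain, 2-acetoxy trans) | C=C([C@H]1[C@@H](O[Si](C)(C)C(C)(C)C)C=C(C)C(=O)[C@@H]1OC(C)=O)[C@H](CC=C(C)C)OC(=O)/C(C)=C\C
F9 | step 6 | (3S)-2-[2-(acetyloxy)-6-hydroxy-4-methyl-3-oxocyclohex-4-en-1-yl]-6-methylhepta-1,5-dien-3-yl (2Z)-2-methylbut-2-enoate (6-hydroxy cis to the side chain, 2-acetoxy trans) | C=C([C@H]1[C@@H](O)C=C(C)C(=O)[C@@H]1OC(C)=O)[C@H](CC=C(C)C)OC(=O)/C(C)=C\C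
F10 | step 6 | (3S)-2-{2-(acetyloxy)-6-[(chloroacetyl)oxy]-4-methyl-3-oxocyclohex-4-en-1-yl}-6-methylhepta-1,5-dien-3-yl (2Z)-2-methylbut-2-enoate (both acyloxy groups trans to the side chain, ring configuration as in 15) | C=C([C@H]1[C@H](OC(=O)CCl)C=C(C)C(=O)[C@@H]1OC(C)=O)[C@H](CC=C(C)C)OC(=O)/C(C)=C\C
F11 | step 6 | (3S)-2-{3-(acetyloxy)-5-[(chloroacetyl)oxy]-1-methyl-2-oxo-7-oxabicyclo[4.1.0]heptan-4-yl}-6-methylhepta-1,5-dien-3-yl (2Z)-2-methylbut-2-enoate (ring configuration as in 16) | C=C([C@H]1[C@H](OC(=O)CCl)[C@H]2O[C@@]2(C)C(=O)[C@@H]1OC(C)=O)[C@H](CC=C(C)C)OC(=O)/C(C)=C\C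
F12 | step 8 | (3S)-2-(2,6-dihydroxy-4-methyl-3-oxocyclohex-4-en-1-yl)-6-methylhepta-1,5-dien-3-yl (2Z)-2-methylbut-2-enoate (hydroxyls cis to each other and trans to the side chain, ring configuration as in 14) | C=C([C@H]1[C@H](O)C=C(C)C(=O)[C@@H]1O)[C@H](CC=C(C)C)OC(=O)/C(C)=C\C
F13 | step 8 | (3S)-2-{6-[(tert-butyldimethylsilyl)oxy]-2-hydroxy-4-methyl-3-oxocyclohex-4-en-1-yl}-6-methylhepta-1,5-dien-3-yl (2Z)-2-methylbut-2-enoate (ring configuration as in 14) | C=C([C@H]1[C@H](O[Si](C)(C)C(C)(C)C)C=C(C)C(=O)[C@@H]1O)[C@H](CC=C(C)C)OC(=O)/C(C)=C\C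
F14 | step 8 | (3S)-2-{2-(acetyloxy)-6-[(tert-butyldimethylsilyl)oxy]-4-methyl-3-oxocyclohex-4-en-1-yl}-6-methylhepta-1,5-dien-3-yl (2Z)-2-methylbut-2-enoate (ring configuration as in 15) | C=C([C@H]1[C@H](O[Si](C)(C)C(C)(C)C)C=C(C)C(=O)[C@@H]1OC(C)=O)[C@H](CC=C(C)C)OC(=O)/C(C)=C\C
F15 | step 8 | (3S)-2-{3-(acetyloxy)-5-[(tert-butyldimethylsilyl)oxy]-1-methyl-2-oxo-7-oxabicyclo[4.1.0]heptan-4-yl}-6-methylhepta-1,5-dien-3-yl (2Z)-2-methylbut-2-enoate (ring configuration as in 16) | C=C([C@H]1[C@H](O[Si](C)(C)C(C)(C)C)[C@H]2O[C@@]2(C)C(=O)[C@@H]1OC(C)=O)[C@H](CC=C(C)C)OC(=O)/C(C)=C\C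
F16 | step 7 | methylenated cycloadduct: 3-methyl-7-oxabicyclo[2.2.1]hept-2-ene carrying the (3S)-3-(angeloyloxy)-6-methylhepta-1,5-dien-2-yl group endo at C-6 and the di-tert-butylsilylenedioxy bridge from bridgehead C-4 to exo C-5 | C=C([C@H]1[C@H]2C=C(C)[C@@]3(O2)O[Si](C(C)(C)C)(C(C)(C)C)O[C@H]13)[C@H](CC=C(C)C)OC(=O)/C(C)=C\C
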